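(All constants stand for no real mixture; what happens was integrated by code.)

Count amounts as fractions of the D and Z charged together; G is charged at that same amount, and each D or Z converted takes one G.

    G + L + Z → L + X (k1 = 3.7 × 10⁷ M⁻² s⁻¹)
    G + L + D → L + E (k2 = 1.1 × 10⁸ M⁻² s⁻¹)
    D + J ⇌ Z + J, rate k3*[J]*[D] forward; the back reaction follows from the equilibrium constant (k3 = 1600 M⁻¹ s⁻¹)
    G → Q (k4 = 0.015 s⁻¹)

| setting | oak | alder | maple | larch |
|---|---|---|---|---|
| D | 0.50 mM | 0.50 mM | 0.50 mM | 0.50 mM |
| G | 1.00 mM | 1.00 mM | 1.00 mM | 1.00 mM |
| L | 2.5 µM | 2.5 µM | 2.5 µM | 2.5 µM |
| J | 100 µM | 100 µM | 100 µM | 100 µM |
| Z | 0.50 mM | 0.50 mM | 0.50 mM | 0.50 mM |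
| time | 3.0 s |  |  | 3.0 s |
| remark | a tube with plug flow, the mixed feed as stated, residence time 3.0 s | one stirred flow tank at steady state, fed with the mixture as stated, mean residence time 30.0 s | a single well-mixed tank run continuously and read at steady state, 3.0 s in it on average | everything together in a closed stirred flask, run for 3.0 s |
1. the set-up with the highest share of E in all that became E or X, at the outlet or at the end ("none" if the first two lie within 2 percentage points) (oak / alder / maple / larch / none)
2. share of E in all that became E or X, at the outlet or at the end, oak
3. share of E in all that became E or X, at the outlet or at the end, alder
4. share of E in all that became E or X, at the outlet or at the end, maple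
5. share of E in all that became E or X, at the outlet or at the end, larch
- L is single-handed; D and Z are mirror images of each other, charged as a racemate, each of them at the stated concentration
- the stated concentrations are those of everything mixed, before any reaction; amounts are the same in each set-up
- run time (oak): 3.0 s

Set the time constants in a ladder, shortest first. With D and Z swapping at 0.160 s⁻¹ each way, a gap between them closes in 3.13 s. Fresh G drains D in 3.64 s and Z in 10.8 s, a selectivity factor of 2.97. D therefore falls behind Z, but the swap is a little quicker than the drain of D; the two times are of like size, so expect D to trail Z with the swap closing part of the gap. G leaks to Q in 66.7 s, so set that aside for oak and larch, and keep it for the tanks.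

A tank holds one composition, so it has no curve to average. Its balances give D over Z as one minus the lag: the drain of D minus the drain of Z, divided by the sum of the drain of D, both swaps and the flush rate, the inverse of the residence time. The share of E is then the selectivity factor times D over Z, divided by that product plus one.

To find G in a tank, treat D and Z as one pool drained at the mean of the two rates, with G falling alongside it and leaking to Q. In alder, this gives G of 0.274. The lag is 0.0501 s⁻¹ over 0.429 s⁻¹, or 0.117, D's shortfall behind Z as a fraction of Z, so the share is 72.4 %. In maple, G is 0.693, the lag 0.150 and the share 71.7 %.

Oak and larch run the same curve, since both give 3.0 s of reaction. Replace G by its mean over that time, 0.796, let the lag climb from zero, and take its mean, 0.144. The share is 71.8 %. See how much the fall of G matters in this reckoning: with G held at its charge, the lag is 0.176 and the share 71.0 %. Alder stands highest in this reckoning, but its lead of 0.60 percentage points over oak and larch is below the margin, so commit to none.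

The forecast gave 70.4 % for oak and 70.4 % for larch, lower than this reckoning, with 72.4 % for alder, 71.6 % for maple and none as best, holding that “the tanks do slightly better because D and Z stay closer together”.

The simulation gives none, with oak at 71.9 %, larch at 71.9 %, alder at 72.4 % and maple at 71.6 %. Now take the swap out of alder's lag of 0.117: remove both swaps from the bottom of the fraction and keep G at 0.274, and the lag becomes 0.460, which gives a share of 61.6 %. The alder run with the step from D to Z struck out, both ways, reads 61.2 %.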